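If substrate falls pseudo-first-order under a free catalyst that dies on the clock, a charge of catalyst holds a fixed number of e-foldings of substrate, and that number can be read from where substrate stalls.

| flask | substrate | partner | capture agent | free catalyst | remark | time |
|---|---|---|---|---|---|---|
| Monday's | 0.40 M | 0.36 M | 0.40 M | 4 mM | run made earlier |  |
| Saturday's | 0.40 M | 0.36 M | 0.40 M | 2.7 mM | run made earlier |  |
| Wednesday's | 0.40 M | 0.36 M | 0.40 M | 6 mM | run made earlier |  |
| birch | 0.40 M | 0.360 M (fed, over 1.5 h) | 0.400 M | 4.0 mM | all else is in the flask from the start; the feed brings no volume worth counting | 4.0 h |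
| oak | 0.40 M (fed, over 1.5 h) | 0.360 M | 0.400 M | 4.0 mM | all else is in the flask from the start; the feed brings no volume worth counting | 4.0 h |
| maple | 0.40 M (in portions, 4, over 1.5 h) | 0.360 M | 0.400 M | 4.0 mM | first portion at the start, last at 1.5 h | 4.0 h |
| alder | 0.40 M | 0.360 M | 0.400 M | 4.0 mM | everything together at the start | 4.0 h |

- Monday's (time / h: product / %, trapped intermediate / %, substrate / %): 0.167: 7.1, 3.2, 31.6; 0.500: 21.7, 11.1, 7.9; 0.833: 28.7, 18.5, 3.5; 1.33: 33.5, 26.3, 2.0; 2.00: 35.5, 33.6, 0.9; 2.50: 36.0, 37.7, 1.1
- Saturday's (time / h: product / %, trapped intermediate / %, substrate / %): 0.500: 12.7, 10.4, 16.8; 1.00: 20.1, 20.9, 7.9; 1.50: 22.3, 29.1, 5.6; 2.00: 24.0, 34.9, 4.9; 2.50: 24.8, 39.8, 4.6; 3.00: 24.9, 43.5, 4.2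
- Wednesday's (time / h: product / %, trapped intermediate / %, substrate / %): 0.250: 19.9, 6.1, 9.8; 0.417: 29.6, 9.6, 3.6; 0.667: 38.4, 15.4, 1.1; 1.33: 46.4, 24.4, 0.5; 2.00: 49.1, 29.8, 0; 3.00: 49.5, 34.7, 0.4

(readings scatter by 0.3 percentage points)

- what is said of product includes idle complex
- the earlier runs were read with a standard deviation of 0.3 percentage points
- candidate steps: substrate + free catalyst -> free catalyst + open intermediate; free catalyst + open intermediate <-> catalyst intermediate; partner + catalyst intermediate -> free catalyst + product; free catalyst + product <-> idle complex; free catalyst -> spent catalyst; open intermediate + capture agent -> trapped intermediate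

1. the flask that comes out highest in share of product in product plus trapped intermediate, or "all alike" when all lie within 1.5 percentage points (birch / oak / maple / alder / all alike)
2. share of product in product plus trapped intermediate at the end, birch
3. share of product in product plus trapped intermediate at the end, oak
4. share of product in product plus trapped intermediate at the end, maple
5. share of product in product plus trapped intermediate at the end, alder

Saturday's run stalls near 4.2% of its substrate, which makes 1.17 mM⁻¹ the catalyst exposure, the e-foldings of substrate per unit of catalyst charged, over that catalyst's whole life. A charge of 4.0 mM therefore holds 4.70 e-foldings. Monday's first reading has already spent part of them, and the remainder reads as a first-order catalyst loss of 1.69 h⁻¹, so the catalyst's half-life, as read, of about 0.411 h is shorter than the 1.5 h addition.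

In this reckoning a dose of substrate entering late meets the exposure still unspent, and the fraction of it that survives is the exponential of minus that exposure. This reckoning, averaged over maple's portions, leaves 31.2% of maple's substrate unturned. Replacing oak's steady feed by its mean over the same times leaves 30.0% in oak. Alder repeats Monday's charge, whose last reading gives a share of 48.8% while trapped intermediate is still climbing, so alder should end below that. Monday's, Saturday's and Wednesday's runs charge partner alike at 0.36 M, so this reckoning leaves birch open.

The forecast names birch, with birch at 45%, oak at 20%, maple at 25% and alder at 44%, holding that “Feeding substrate wastes the catalyst's short life”.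

The flasks give birch 32.4%, oak 22.9%, maple 28.4% and alder 44.3%, so alder stands highest, and birch ends 13 percentage points under the forecast.

    substrate + free catalyst → free catalyst + open intermediate (k = 0.619 M⁻¹ s⁻¹)
    free catalyst + open intermediate ⇌ catalyst intermediate (K = 3.00 M⁻¹, k = 0.146 M⁻¹ s⁻¹)
    partner + catalyst intermediate → free catalyst + product (k = 0.376 M⁻¹ s⁻¹)
    free catalyst + product ⇌ idle complex (K = 0.768 M⁻¹, k = 0.00180 M⁻¹ s⁻¹)
    free catalyst → spent catalyst (k = 5.23 × 10⁻⁴ s⁻¹)
    open intermediate + capture agent → trapped intermediate (k = 3.16 × 10⁻⁴ M⁻¹ s⁻¹)

Oak ends with 31.8% of its substrate unturned, against the 30.0% reckoned. The largest single effect on the gap in share between alder and oak is the death of free catalyst: with that step taken away, the gap moves from 21 points to −0.71 points. In a further flask like oak but with 0.016 M of free catalyst, the exposure gives 18.8 e-foldings and, by the same mean, 4.75% of substrate left. That flask gives 4.21% left and a share of 53.3%.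

(The runs were computed with constants of no real substance, noise included.)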